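**Retrosynthetic overview**
- The last bonds made are the two catechol C–O bonds (one new OH on ring B, one on ring C), by a twofold magnesium-templated ortho-C–H hydroxylation of a biaryl bis-phenol.
- The bis-phenol comes from hydrogenation of a bis-stilbene, itself from a double Wittig reaction of a biaryl dialdehyde with the 3-methoxybenzyl ylide (this brings in rings A and D).
- The biaryl dialdehyde (ring B–ring C bond) comes from a one-pot borylation/Suzuki coupling of two bromo-hydroxybenzaldehydes.
- No ring is constructed: rings A–D are all bought as benzene rings. Assembly order is the B–C biaryl first, then rings A and D through the two chains, then the two oxygens.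

Assumption: the target has no stereocentre and its biaryl axis carries only two ortho substituents (an OH and a CH2CH2Ar chain), so it is not configurationally stable; the compound is achiral and is made as the single species drawn.

Ring labels: rings A and D are the 3-methoxyphenyl rings. Ring B is the inner ring whose biaryl bond is ortho to an OH (primed locants). Ring C is the inner ring whose biaryl bond is para to an OH and ortho to its chain (unprimed locants).

**Step 1**
Reactants: 1 2-bromo-5-hydroxybenzaldehyde; 2 3-bromo-4-hydroxybenzaldehyde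
Product: 4 2',4-dihydroxy-[1,1'-biphenyl]-2,5'-dicarbaldehyde, via pinacol boronate 3 (not isolated)
Conditions: 1 (1.1 equiv), B2pin2 (1.15 equiv), Pd(dppf)Cl2 (3 mol %), KOAc, 1,4-dioxane, 90 °C; then 2 (1.0 equiv), 2 M aq K3PO4, 90 °C
Reagents that add atoms: bis(pinacolato)diboron, CC1(C)OB(OC1(C)C)B1OC(C)(C)C(C)(C)O1 (its boryl group is carried by 3 only and is lost again on the way to 4)
Why: Miyaura borylation of the ortho-formyl-activated aryl bromide 1 is followed in the same flask, on the same zerovalent palladium cycle, by Suzuki–Miyaura coupling with bromophenol 2; both stages tolerate free phenols and aldehydes, and no stereocentre is formed.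

**Step 2**
Reactants: 4 2',4-dihydroxy-[1,1'-biphenyl]-2,5'-dicarbaldehyde; 5 (3-methoxybenzyl)triphenylphosphonium chloride
Product: 7 2,5'-bis[2-(3-methoxyphenyl)ethenyl]-[1,1'-biphenyl]-2',4-diol (E/Z mixture at both alkenes), via benzylidene phosphorane 6 (not isolated)
Conditions: 5 (2.6 equiv), KOtBu (5.2 equiv), THF/DMF, 0 °C; then 4, 0 → 60 °C
Reagents that add atoms: none
Why: Twofold Wittig olefination by the semi-stabilised ylide 6; the extra base holds both phenols as potassium phenoxides, which slows but does not stop carbonyl addition at 60 °C, and the E/Z ratio does not matter because both alkenes are hydrogenated next.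

**Step 3**
Reactants: 7 2,5'-bis[2-(3-methoxyphenyl)ethenyl]-[1,1'-biphenyl]-2',4-diol
Product: 8 2,5'-bis[2-(3-methoxyphenyl)ethyl]-[1,1'-biphenyl]-2',4-diol
Conditions: H2 (1 atm), 10% Pd/C (zerovalent palladium on carbon), EtOAc/MeOH, rt
Reagents that add atoms: none
Why: Heterogeneous catalytic hydrogenation saturates both stilbene C=C bonds of either geometry, while aryl ethers, phenols and the biaryl are inert; no stereocentre arises.

**Step 4**
Reactants: 8 2,5'-bis[2-(3-methoxyphenyl)ethyl]-[1,1'-biphenyl]-2',4-diol
Product: 10 isoplagilin (2,5'-bis[2-(3-methoxyphenyl)ethyl]-[1,1'-biphenyl]-2',3',4,5-tetrol), via bis(chloromagnesium) phenoxide 9 (not isolated)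
Conditions: i-PrMgCl (2.0 equiv), THF, 0 °C, then solvent switch to PhMe; (1S)-(+)-(10-camphorsulfonyl)oxaziridine (2.1 equiv), −20 → 40 °C; aq NH4Cl/Na2S2O4 work-up
Reagents that add atoms: (1S)-(+)-(10-camphorsulfonyl)oxaziridine, CC1(C)[C@@H]2CC[C@]13CS(=O)(=O)[N@]1O[C@]13C2 (one oxygen atom to each inner ring; the reagent's configuration is immaterial); isopropylmagnesium chloride, CC(C)[Mg]Cl (its MgCl is carried by 9 only)
Why: Proposed new method: each aryloxymagnesium chloride of 9 binds a sulfonyl oxygen of the oxaziridine at divalent magnesium and passes the electrophilic oxaziridine oxygen to its own ortho carbon within the chelate (the template logic of magnesium-mediated ortho-formylation of phenols), the resulting 6-oxidocyclohexadienone tautomerises to a chelated magnesium catecholate that is less carbon-nucleophilic than the phenoxide, and the hindered cyclic sulfonyl ketimine by-product cannot add back to the arene; ring B has only one free ortho carbon (C3') and ring C reacts at C5, the ortho carbon remote from its chain; the closest known reaction types are the Davis oxaziridine hydroxylation of enolates and the Lewis-acid-catalysed hydroxylative dearomatisation of 2-naphthols with N-sulfonyl oxaziridines, neither yet shown as an aromatising ortho-hydroxylation of simple phenols.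

**Compound list**
1 | 2-bromo-5-hydroxybenzaldehyde | O=Cc1cc(O)ccc1Br | starting material
2 | 3-bromo-4-hydroxybenzaldehyde | O=Cc1ccc(O)c(Br)c1 | starting material
3 | 5-hydroxy-2-(4,4,5,5-tetramethyl-1,3,2-dioxaborolan-2-yl)benzaldehyde (not isolated) | O=Cc1cc(O)ccc1B1OC(C)(C)C(C)(C)O1 | intermediate
4 | 2',4-dihydroxy-[1,1'-biphenyl]-2,5'-dicarbaldehyde | O=Cc1ccc(O)c(-c2ccc(O)cc2C=O)c1 | intermediate
5 | (3-methoxybenzyl)triphenylphosphonium chloride | COc1cccc(C[P+](c2ccccc2)(c2ccccc2)c2ccccc2)c1.[Cl-] | starting material
6 | (3-methoxybenzylidene)triphenylphosphorane (not isolated) | COc1cccc(C=P(c2ccccc2)(c2ccccc2)c2ccccc2)c1 | intermediate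
7 | 2,5'-bis[2-(3-methoxyphenyl)ethenyl]-[1,1'-biphenyl]-2',4-diol (E/Z mixture, alkene geometry left open) | COc1cccc(C=Cc2ccc(O)c(-c3ccc(O)cc3C=Cc3cccc(OC)c3)c2)c1 | intermediate
8 | 2,5'-bis[2-(3-methoxyphenyl)ethyl]-[1,1'-biphenyl]-2',4-diol | COc1cccc(CCc2ccc(O)c(-c3ccc(O)cc3CCc3cccc(OC)c3)c2)c1 | intermediate
9 | bis(chloromagnesium) 2,5'-bis[2-(3-methoxyphenyl)ethyl]-[1,1'-biphenyl]-2',4-diolate (not isolated) | COc1cccc(CCc2ccc(O[Mg]Cl)c(-c3ccc(O[Mg]Cl)cc3CCc3cccc(OC)c3)c2)c1 | intermediate
10 | isoplagilin, 2,5'-bis[2-(3-methoxyphenyl)ethyl]-[1,1'-biphenyl]-2',3',4,5-tetrol (achiral) | COc1cccc(CCc2cc(O)c(O)c(-c3cc(O)c(O)cc3CCc3cccc(OC)c3)c2)c1 | target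

**Totals**
Total step count: 4. Longest linear sequence: 4 steps (1 → 4 → 7 → 8 → 10).

**Three steps most likely to fail, with fallbacks**

Step 4 (proposed new hydroxylation; the most likely to fail). The magnesium phenoxides may be too weak as carbon nucleophiles for the oxaziridine. The catechol may be oxidised further. Ring C may react partly at C3, next to its chain. The fallback uses known chemistry and sets out from 8. 2-Iodoxybenzoic acid (IBX, 2.4 equiv) in DMF at 0 °C to rt oxidises each phenol, through an aryloxy-iodane and oxygen transfer to the less hindered ortho carbon, to the bis(ortho-quinone) F1. This is not isolated but reduced in the same flask with aqueous Na2S2O4, and the fallback comes back to the route at 10. It passes through the quinone oxidation level, so the reduction must follow promptly to avoid cyclisation of the ring B hydroxyl onto the ring C quinone.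

Step 1 (one-pot borylation/Suzuki coupling on unprotected bromo-hydroxybenzaldehydes). The phenols may interfere with borylation, the ortho-formyl boronate may protodeboronate, or homocoupling may compete. The fallback sets out from 1 and 2 and changes to a protected, stepwise sequence. O-Benzylation (BnBr, K2CO3, DMF) gives 5-(benzyloxy)-2-bromobenzaldehyde F2 and 4-(benzyloxy)-3-bromobenzaldehyde F3. F2 is borylated (B2pin2, Pd(dppf)Cl2, KOAc, dioxane) and the isolated 5-(benzyloxy)-2-(4,4,5,5-tetramethyl-1,3,2-dioxaborolan-2-yl)benzaldehyde F4 is coupled with F3 (Pd(dppf)Cl2, aq K3PO4, dioxane) to 2',4-bis(benzyloxy)-[1,1'-biphenyl]-2,5'-dicarbaldehyde F5. Wittig olefination with ylide 6 gives 2',4-bis(benzyloxy)-2,5'-bis[2-(3-methoxyphenyl)ethenyl]-1,1'-biphenyl F6. Hydrogenation (H2, Pd/C) then saturates both alkenes and cleaves both benzyl ethers, and the fallback comes back to the route at 8.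

Step 2 (double Wittig on a bis-phenoxide dialdehyde). The ring B aldehyde sits para to a phenoxide and may be too weakly electrophilic for the semi-stabilised ylide, and the dipotassium salt may be poorly soluble. The fallback sets out from 4 and replaces olefination by addition and dehydration. Excess 3-methoxybenzylmagnesium chloride (commercial THF solution, 5 equiv, 0 °C; two equivalents are spent on the phenols) gives 2,5'-bis[1-hydroxy-2-(3-methoxyphenyl)ethyl]-[1,1'-biphenyl]-2',4-diol F7 as a diastereomer mixture. Acid-catalysed dehydration (p-TsOH, PhMe, 80 °C) gives the stilbenes, and the fallback comes back to the route at 7, ahead of the hydrogenation.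

**Further compounds**
F1 | step 4 | bis(ortho-quinone) of 10 (rings B and C each as a 1,2-benzoquinone) | COc1cccc(CCC2=CC(=O)C(=O)C(C3=CC(=O)C(=O)C=C3CCc3cccc(OC)c3)=C2)c1
F2 | step 1 | 5-(benzyloxy)-2-bromobenzaldehyde | O=Cc1cc(OCc2ccccc2)ccc1Br
F3 | step 1 | 4-(benzyloxy)-3-bromobenzaldehyde | O=Cc1ccc(OCc2ccccc2)c(Br)c1
F4 | step 1 | 5-(benzyloxy)-2-(4,4,5,5-tetramethyl-1,3,2-dioxaborolan-2-yl)benzaldehyde | O=Cc1cc(OCc2ccccc2)ccc1B1OC(C)(C)C(C)(C)O1
F5 | step 1 | 2',4-bis(benzyloxy)-[1,1'-biphenyl]-2,5'-dicarbaldehyde | O=Cc1ccc(OCc2ccccc2)c(-c2ccc(OCc3ccccc3)cc2C=O)c1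
F6 | step 1 | 2',4-bis(benzyloxy)-2,5'-bis[2-(3-methoxyphenyl)ethenyl]-1,1'-biphenyl (E/Z mixture, alkene geometry left open) | COc1cccc(C=Cc2ccc(OCc3ccccc3)c(-c3ccc(OCc4ccccc4)cc3C=Cc3cccc(OC)c3)c2)c1
F7 | step 2 | 2,5'-bis[1-hydroxy-2-(3-methoxyphenyl)ethyl]-[1,1'-biphenyl]-2',4-diol (diastereomer mixture) | COc1cccc(CC(O)c2ccc(O)c(-c3ccc(O)cc3C(O)Cc3cccc(OC)c3)c2)c1
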